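**Retrosynthetic overview**
1. Target: 3-henicosyl-2-hydroxy-5-methoxy-1,4-benzoquinone (ring C1=O, C2–OH, C3–chain, C4=O, C5–OMe, C6–H; chain C1′ to C21′). The one strategic disconnection is C3–C1′, made last on the unprotected quinone at its final oxidation level.
2. The bond is formed by a three-component reductive alkylation: 2-hydroxy-5-methoxy-1,4-benzoquinone, henicosanal (C1′ one oxidation level too high) and Hantzsch ester, whose hydride removes the extra oxidation level in the same flask.
3. Enabling feature: ring atoms HO–C2=C3(H)–C4=O are a vinylogous carboxylic acid (a masked cyclic 1,3-dione). C3 is therefore a carbon nucleophile, and the ring can hold the condensation product as a quinone methide that accepts hydride at C1′. The MeO–C5=C6(H)–C1=O half is a capped vinylogous ester and stays silent, which fixes the regiochemistry.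
4. Precursors: the hydroxyquinone by mono-saponification of 2,5-dimethoxy-1,4-benzoquinone; the aldehyde by oxidation of henicosan-1-ol.
5. Ring formation: none. The single six-membered quinone ring is bought ready-made.

Key step: step 3

Remark: the target is achiral and is treated as the 2-hydroxy-1,4-quinone tautomer drawn, with an unbranched C21 chain; henicosan-1-ol and 2,5-dimethoxy-1,4-benzoquinone are taken as catalogue compounds.

Step 1
Reactants: 1 henicosan-1-ol
Product: 2 henicosanal
Conditions: TEMPO (10 mol%), PhI(OAc)2 (1.1 equiv), CH2Cl2, 30 °C
Reagents that add atoms: none
Why: The oxoammonium species generated from TEMPO and PhI(OAc)2 oxidises the primary alcohol to the aldehyde, and with no water present to hydrate the aldehyde, over-oxidation to the acid is not expected (TEMPO-catalysed alcohol oxidation).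

Step 2
Reactants: 3 2,5-dimethoxy-1,4-benzoquinone
Product: 5 2-hydroxy-5-methoxy-1,4-benzoquinone, via sodium quinonolate 4 (not isolated)
Conditions: NaOH (1.0 equiv), H2O–MeOH, 0 → 25 °C; then aq. HCl to pH 1
Reagents that add atoms: sodium hydroxide, [Na+].[OH-]
Why: Saponification of a vinylogous methyl ester by conjugate addition of hydroxide and loss of methoxide (addition–elimination) should stop after one methoxy group, because the anionic vinylogous carboxylate 4 is a far poorer acceptor for a second hydroxide, and acidification then liberates 5.

Step 3
Reactants: 5 2-hydroxy-5-methoxy-1,4-benzoquinone; 2 henicosanal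
Product: 7 3-henicosyl-2-hydroxy-5-methoxy-1,4-benzoquinone, via quinone methide 6 (not isolated)
Conditions: L-proline (20 mol%), Hantzsch ester (diethyl 2,6-dimethyl-1,4-dihydropyridine-3,5-dicarboxylate, 1.2 equiv), CH2Cl2, 25 °C, N2; work-up in air
Reagents that add atoms: none
Why: L-Proline activates aldehyde 2 as an iminium ion that is attacked by C3 of 5, the α-carbon of the vinylogous acid HO–C2=C3–C4=O, and loss of proline gives the quinone methide 6 (Knoevenagel condensation), whose exocyclic carbon C1′ then accepts hydride from the Hantzsch ester, after which tautomerisation returns the 2-hydroxy-1,4-quinone with the saturated chain on C3. The closest known reaction type is the organocatalytic three-component reductive alkylation of 2-hydroxy-1,4-naphthoquinone, 2,5-dihydroxy-1,4-benzoquinone and cyclic 1,3-diones with aliphatic aldehydes and Hantzsch ester. No ring is closed and no stereocentre is formed. Site selectivity for C3 over C6 is needed and is secured by the substrate, because only C3 lies between the ionisable C2 enol and the C4 carbonyl, whereas C6 belongs to the O-methylated vinylogous ester, which is neither acidic nor comparably nucleophilic. Mono-alkylation must win over conjugate addition of a second molecule of 5 to 6, which is secured by having the hydride donor present in excess from the outset and by the fact that C3 of 7 is fully substituted and cannot condense again. Hydride transfer to the quinone carbonyls should be slow for this electron-rich quinone, and any hydroquinone that forms should be re-oxidised by air during work-up.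

**Compound list**
1 | henicosan-1-ol (unbranched C21 primary alcohol) | CCCCCCCCCCCCCCCCCCCCCO | starting material
2 | henicosanal (unbranched C21 aldehyde) | CCCCCCCCCCCCCCCCCCCCC=O | intermediate
3 | 2,5-dimethoxy-1,4-benzoquinone (2,5-dimethoxycyclohexa-2,5-diene-1,4-dione) | COC1=CC(=O)C(OC)=CC1=O | starting material
4 | sodium 4-methoxy-3,6-dioxocyclohexa-1,4-dien-1-olate (sodium salt of 5) | [Na+].[O-]C1=CC(=O)C(OC)=CC1=O | intermediate
5 | 2-hydroxy-5-methoxy-1,4-benzoquinone | OC1=CC(=O)C(OC)=CC1=O | intermediate
6 | 3-henicosylidene-5-methoxycyclohex-5-ene-1,2,4-trione (quinone methide; transient, exocyclic alkene geometry undefined and of no consequence) | CCCCCCCCCCCCCCCCCCCCC=C1C(=O)C(=O)C=C(OC)C1=O | intermediate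
7 | 3-henicosyl-2-hydroxy-5-methoxy-1,4-benzoquinone (achiral) | CCCCCCCCCCCCCCCCCCCCCC1=C(O)C(=O)C=C(OC)C1=O | target

**Route summary**
Total step count: 3. Longest linear sequence: 2 steps (step 1 then step 3, or step 2 then step 3).

**Steps most likely to fail**

Step 3 is the riskiest. The quinone methide may be intercepted by a second molecule of the hydroxyquinone (bis-quinonylalkane formation) before hydride arrives. The Hantzsch ester may also reduce the quinone faster than condensation takes place, and the enolisable aldehyde may self-condense under amine catalysis. The fallback sets out from 3 and comes back to the route at 7. A silver-catalysed decarboxylative radical alkylation (Minisci-type) of 3 with docosanoic acid (CCCCCCCCCCCCCCCCCCCCCC(=O)O) would be run with AgNO3 (cat.) and (NH4)2S2O8 in MeCN–H2O at 75 °C, with 3 in excess to limit double alkylation. The two ring C–H positions of 3 are equivalent, so this should give 3-henicosyl-2,5-dimethoxy-1,4-benzoquinone F1 without a regiochemical question. Selective acid hydrolysis (HClO4, 1,4-dioxane, 25 °C) should then cleave the C2 methoxy group, which is flanked by the chain, twisted out of conjugation and hence the more labile vinylogous ester, and so give 7.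

Step 2 is next. Hydrolysis may run on to loss of the second methyl group, or stall because 3 is poorly soluble, leaving a mixture that is hard to separate. The fallback sets out from 3 and comes back to the route at 7, turning the over-reaction into the plan. Exhaustive saponification (excess aq. NaOH, 60 °C; then HCl) should give 2,5-dihydroxy-1,4-benzoquinone F2. The three-component reductive alkylation of F2 with aldehyde 2 (L-proline, Hantzsch ester, CH2Cl2–EtOH, 25 °C, F2 in excess to favour mono-alkylation) should give 2,5-dihydroxy-3-henicosyl-1,4-benzoquinone F3. Acid-catalysed mono-O-methylation (MeOH, cat. H2SO4, 50 °C, stopped at the mono-ether stage) is expected at the unhindered C5 hydroxyl, since the C2 hydroxyl is shielded by the chain, and should give 7.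

Step 1 is the least risky. The waxy alcohol may dissolve incompletely and convert only partly; the aldehyde may be over-oxidised or form an ester through its hemiacetal; and the isolated aldehyde may autoxidise on storage. The fallback sets out from 1 and comes back to the route at 2. Tosylation (TsCl, pyridine, DMAP cat., CH2Cl2, 25 °C) should give henicosyl 4-methylbenzenesulfonate F4. Kornblum oxidation (DMSO, NaHCO3, 150 °C, short heating) should then give 2 by displacement and elimination, a path that cannot over-oxidise.

Further compounds
F1 | step 3 | 3-henicosyl-2,5-dimethoxy-1,4-benzoquinone | CCCCCCCCCCCCCCCCCCCCCC1=C(OC)C(=O)C=C(OC)C1=O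
F2 | step 2 | 2,5-dihydroxy-1,4-benzoquinone | OC1=CC(=O)C(O)=CC1=O
F3 | step 2 | 2,5-dihydroxy-3-henicosyl-1,4-benzoquinone | CCCCCCCCCCCCCCCCCCCCCC1=C(O)C(=O)C=C(O)C1=O
F4 | step 1 | henicosyl 4-methylbenzenesulfonate | CCCCCCCCCCCCCCCCCCCCCOS(=O)(=O)c1ccc(C)cc1
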